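**Assumptions (one line each)**
- Numbering follows the chain from the ethyl ketone: C3=O, C5‑OH, C6‑CH2OH, C7=O, C8‑CH2OH, C9‑OH, C10/C11 epoxide, C12‑Me, C13=C14; the SMILES decodes to 5S,6S,8R,9S,10R,11S,12S,13Z, with C9 and C12 cis on the epoxide (so the precursor alkene is Z).
- The open‑chain diketone is the target; it will be isolated in equilibrium with its C3 hemiketal (myriaporone 3).
- In Step 15 the antipode of the menthone‑derived bromoborane that gives the 5S,6S adduct is used; I could not fix from memory which menthone enantiomer that is, so it must be confirmed on a model aldol (both menthones are commercial).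

**Retrosynthetic overview**
1. The C10–C11 epoxide is the only ring and is formed last, by C9‑OH‑directed epoxidation of the (Z)‑trisubstituted allylic alcohol 22.
2. C8–C9: substrate‑controlled anti boron aldol of the C1–C8 ketone 19 with the (Z,Z)‑dienal 9 (C9–C15).
3. C5–C6: reagent‑controlled anti boron aldol of the symmetric ketone 14 with the masked β‑keto aldehyde 17 (C1–C5).
4. 9 comes from (R)‑Roche ester (Z‑Wittig, then Still–Gennari); 14 from dimethyl acetonedicarboxylate; 17 from methyl 3‑oxopentanoate.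

---

**Fragment A: dienal 9 (C9–C15)**

Step 1
Reactants: 1 methyl (R)‑3‑hydroxy‑2‑methylpropanoate
Product: 2 methyl (R)‑3‑[(tert‑butyldimethylsilyl)oxy]‑2‑methylpropanoate
Conditions: TBSCl, imidazole, DMF, 0 °C → rt
Reagents that add atoms: TBSCl, CC(C)(C)[Si](C)(C)Cl
Why: Silyl protection of the primary alcohol; the stereocentre (future C12) is untouched.

Step 2
Reactants: 2
Product: 3 (R)‑3‑[(tert‑butyldimethylsilyl)oxy]‑2‑methylpropanal
Conditions: DIBAL‑H (1.05 equiv), CH2Cl2, −78 °C; MeOH, Rochelle salt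
Reagents that add atoms: none
Why: Partial ester reduction through the tetrahedral aluminate, stable at −78 °C; the α‑centre is retained if the aldehyde is used crude.

Step 3
Reactants: 3
Product: 4 (S,Z)‑tert‑butyldimethyl[(2‑methylpent‑3‑en‑1‑yl)oxy]silane
Conditions: EtPPh3Br, KHMDS, THF, −78 °C → rt
Reagents that add atoms: ethyltriphenylphosphonium bromide, CC[P+](c1ccccc1)(c1ccccc1)c1ccccc1.[Br-]
Why: Salt‑free Wittig reaction of a non‑stabilised ylide gives the Z alkene (C13=C14) under kinetic control.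

Step 4
Reactants: 4
Product: 5 (S,Z)‑2‑methylpent‑3‑en‑1‑ol
Conditions: TBAF, THF, 0 °C → rt (volatile; concentrate cold)
Reagents that add atoms: none
Why: Fluoride desilylation; no stereocentre is affected.

Step 5
Reactants: 5
Product: 6 (S,Z)‑2‑methylpent‑3‑enal
Conditions: Dess–Martin periodinane, NaHCO3, CH2Cl2, 0 °C; used at once as a crude solution
Reagents that add atoms: none
Why: Buffered Dess–Martin oxidation avoids epimerisation or conjugation of the β,γ‑unsaturated α‑chiral aldehyde.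

Step 6
Reactants: 6
Product: 7 ethyl (2Z,4S,5Z)‑2,4‑dimethylhepta‑2,5‑dienoate
Conditions: (CF3CH2O)2P(O)CH(CH3)CO2Et, KHMDS, 18‑crown‑6, THF, −78 °C
Reagents that add atoms: ethyl 2‑[bis(2,2,2‑trifluoroethoxy)phosphoryl]propanoate, CCOC(=O)C(C)P(=O)(OCC(F)(F)F)OCC(F)(F)F
Why: Still–Gennari olefination gives the Z‑trisubstituted enoate (C10=C11, with C9 cis to C12); the cold, non‑equilibrating conditions protect C12.

Step 7
Reactants: 7
Product: 8 (2Z,4S,5Z)‑2,4‑dimethylhepta‑2,5‑dien‑1‑ol
Conditions: DIBAL‑H (2.5 equiv), CH2Cl2, −78 °C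
Reagents that add atoms: none
Why: 1,2‑Reduction of the enoate; both alkene geometries are unchanged.

Step 8
Reactants: 8
Product: 9 (2Z,4S,5Z)‑2,4‑dimethylhepta‑2,5‑dienal
Conditions: activated MnO2, CH2Cl2, rt; used crude
Reagents that add atoms: none
Why: Neutral allylic oxidation keeps the Z enal geometry and the doubly allylic C12 centre.

**Fragment B: symmetric ketone 14 (C6–C8 with both CH2O arms)**

Step 9
Reactants: 10 dimethyl 3‑oxopentanedioate
Product: 11 dimethyl 2,2'‑(1,3‑dioxolane‑2,2‑diyl)diacetate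
Conditions: ethylene glycol, TsOH (cat.), toluene, reflux, Dean–Stark
Reagents that add atoms: ethylene glycol, OCCO
Why: Ketalisation masks the ketone so that both esters can be reduced.

Step 10
Reactants: 11
Product: 12 2,2'‑(1,3‑dioxolane‑2,2‑diyl)diethanol
Conditions: LiAlH4, THF, 0 °C → rt
Reagents that add atoms: none
Why: Hydride reduction of both esters; the ketal is inert.

Step 11
Reactants: 12
Product: 13 2,2‑bis{2‑[(4‑methoxybenzyl)oxy]ethyl}‑1,3‑dioxolane
Conditions: NaH, PMBCl (2.2 equiv), TBAI (cat.), DMF, 0 °C → rt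
Reagents that add atoms: 4‑methoxybenzyl chloride, COc1ccc(CCl)cc1
Why: Williamson etherification; the PMB ethers are needed later as the directing groups in Step 17.

Step 12
Reactants: 13
Product: 14 1,5‑bis[(4‑methoxybenzyl)oxy]pentan‑3‑one
Conditions: PPTS, acetone/H2O, reflux
Reagents that add atoms: water, O
Why: Mild ketal hydrolysis; PMB ethers survive and weak acid avoids retro‑oxa‑Michael loss of PMBOH.

**Fragment C: aldehyde 17 (C1–C5)**

Step 13
Reactants: 15 methyl 3‑oxopentanoate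
Product: 16 methyl 2‑(2‑ethyl‑1,3‑dioxolan‑2‑yl)acetate
Conditions: ethylene glycol, TsOH (cat.), toluene, reflux, Dean–Stark
Reagents that add atoms: ethylene glycol, OCCO
Why: Ketalisation masks the future C3 ketone so that it cannot enolise in the two aldol steps.

Step 14
Reactants: 16
Product: 17 2‑(2‑ethyl‑1,3‑dioxolan‑2‑yl)acetaldehyde
Conditions: DIBAL‑H (1.05 equiv), CH2Cl2, −78 °C
Reagents that add atoms: none
Why: Partial ester reduction at −78 °C; the ketal is unaffected.

**Assembly**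

Step 15
Reactants: 14 and 17
Product: 18 (4S,5S)‑6‑(2‑ethyl‑1,3‑dioxolan‑2‑yl)‑5‑hydroxy‑1‑[(4‑methoxybenzyl)oxy]‑4‑{[(4‑methoxybenzyl)oxy]methyl}hexan‑3‑one (C5 S, C6 S)
Conditions: bis[(menthyl)methyl]boron bromide (Gennari–Paterson reagent), Et3N, CH2Cl2/Et2O, −78 °C, 2 h; then 17, −78 → −25 °C; pH 7 buffer/MeOH/H2O2, 0 °C
Reagents that add atoms: none
Why: Asymmetric boron aldol: the E‑enol borinate reacts through a Zimmerman–Traxler chair to give the 5,6‑anti adduct, and the chiral ligands on boron choose the enolate face (precedent for ethyl ketones is about 75–88% ee; the minor enantiomer is removed as a diastereomer after Step 17).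

Step 16
Reactants: 18
Product: 19 (4S,5S)‑6‑(2‑ethyl‑1,3‑dioxolan‑2‑yl)‑1‑[(4‑methoxybenzyl)oxy]‑4‑{[(4‑methoxybenzyl)oxy]methyl}‑5‑[(triethylsilyl)oxy]hexan‑3‑one
Conditions: TESCl, imidazole, DMF, 0 °C
Reagents that add atoms: chlorotriethylsilane, CC[Si](CC)(CC)Cl
Why: Silylation of C5‑OH leaves the C6 CH2OPMB arm as the only good hydrogen‑bond acceptor on the α'‑centre for Step 17.

Step 17
Reactants: 19 and 9
Product: 20 (2S,3S,5R,6S,7Z,9S,10Z)‑1‑(2‑ethyl‑1,3‑dioxolan‑2‑yl)‑6‑hydroxy‑3,5‑bis{[(4‑methoxybenzyl)oxy]methyl}‑7,9‑dimethyl‑2‑[(triethylsilyl)oxy]dodeca‑7,10‑dien‑4‑one (= 5S,6S,8R,9S,12S in target numbering)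
Conditions: (c‑Hex)2BCl, Et3N, Et2O, −78 → 0 °C, 2 h; then 9, −78 → −25 °C, 16 h; pH 7 buffer/MeOH/H2O2, 0 °C; chromatography
Reagents that add atoms: none
Why: Paterson‑type anti boron aldol: enolisation occurs on the unbranched CH2 side to the E‑enolate, the chair transition state gives 8,9‑anti, and the C6 centre (H eclipsing the enolate, CH2OPMB toward the aldehyde, the bulky C5 silyloxy chain away) directs attack so that the two CH2O arms end up syn, i.e. 8R,9S.

Step 18
Reactants: 20
Product: 21 (2S,3S,5R,6S,7Z,9S,10Z)‑1‑(2‑ethyl‑1,3‑dioxolan‑2‑yl)‑6‑hydroxy‑3,5‑bis(hydroxymethyl)‑7,9‑dimethyl‑2‑[(triethylsilyl)oxy]dodeca‑7,10‑dien‑4‑one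
Conditions: DDQ (2.5 equiv), CH2Cl2/pH 7 buffer (10:1), 0 °C
Reagents that add atoms: none
Why: Oxidative PMB cleavage under neutral conditions tolerates the TES ether, ketal, β‑hydroxy ketone and alkenes; any p‑methoxybenzylidene acetal by‑product is hydrolysed in Step 19.

Step 19
Reactants: 21
Product: 22 (5S,6S,8R,9S,10Z,12S,13Z)‑5,9‑dihydroxy‑6,8‑bis(hydroxymethyl)‑10,12‑dimethylpentadeca‑10,13‑diene‑3,7‑dione
Conditions: PPTS, acetone/H2O (9:1), 50 °C (or 0.5 M HCl, THF, rt)
Reagents that add atoms: water, O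
Why: One mild acid hydrolysis removes the TES ether and the dioxolane, releasing the C3 ketone; no stereocentre is involved and there is no epoxide yet to open.

Step 20
Reactants: 22
Product: 23 myriaporone 4, (5S,6S,8R,9S,10R,11S,12S,13Z)‑10,11‑epoxy‑5,9‑dihydroxy‑6,8‑bis(hydroxymethyl)‑10,12‑dimethylpentadec‑13‑ene‑3,7‑dione
Conditions: mCPBA (1.1 equiv), NaHCO3, CH2Cl2, −30 → −10 °C; neutral work‑up
Reagents that add atoms: mCPBA, O=C(OO)c1cccc(Cl)c1
Why: Hydroxyl‑directed (Henbest) epoxidation: A(1,3) strain in the Z‑allylic alcohol holds C9‑H in the alkene plane, so the peracid is delivered syn to C9‑OH (threo), giving 10R,11S; the trisubstituted allylic alkene reacts well ahead of the C13=C14 Z‑alkene.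

---

**Compound list**
1 | methyl (R)‑3‑hydroxy‑2‑methylpropanoate | COC(=O)[C@H](C)CO | starting material
2 | methyl (R)‑3‑(TBS‑oxy)‑2‑methylpropanoate | COC(=O)[C@H](C)CO[Si](C)(C)C(C)(C)C | intermediate
3 | (R)‑3‑(TBS‑oxy)‑2‑methylpropanal | O=C[C@H](C)CO[Si](C)(C)C(C)(C)C | intermediate
4 | (S,Z)‑TBS ether of 2‑methylpent‑3‑en‑1‑ol | C/C=C\[C@H](C)CO[Si](C)(C)C(C)(C)C | intermediate
5 | (S,Z)‑2‑methylpent‑3‑en‑1‑ol | C/C=C\[C@H](C)CO | intermediate
6 | (S,Z)‑2‑methylpent‑3‑enal | C/C=C\[C@H](C)C=O | intermediate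
7 | ethyl (2Z,4S,5Z)‑2,4‑dimethylhepta‑2,5‑dienoate | C/C=C\[C@H](C)/C=C(C)\C(=O)OCC | intermediate
8 | (2Z,4S,5Z)‑2,4‑dimethylhepta‑2,5‑dien‑1‑ol | C/C=C\[C@H](C)/C=C(C)\CO | intermediate
9 | (2Z,4S,5Z)‑2,4‑dimethylhepta‑2,5‑dienal | C/C=C\[C@H](C)/C=C(C)\C=O | intermediate
10 | dimethyl 3‑oxopentanedioate | COC(=O)CC(=O)CC(=O)OC | starting material
11 | dimethyl 2,2'‑(1,3‑dioxolane‑2,2‑diyl)diacetate | COC(=O)CC1(CC(=O)OC)OCCO1 | intermediate
12 | 2,2'‑(1,3‑dioxolane‑2,2‑diyl)diethanol | OCCC1(CCO)OCCO1 | intermediate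
13 | 2,2‑bis{2‑[(4‑methoxybenzyl)oxy]ethyl}‑1,3‑dioxolane | COc1ccc(COCCC2(CCOCc3ccc(OC)cc3)OCCO2)cc1 | intermediate
14 | 1,5‑bis[(4‑methoxybenzyl)oxy]pentan‑3‑one | COc1ccc(COCCC(=O)CCOCc2ccc(OC)cc2)cc1 | intermediate
15 | methyl 3‑oxopentanoate | CCC(=O)CC(=O)OC | starting material
16 | methyl 2‑(2‑ethyl‑1,3‑dioxolan‑2‑yl)acetate | CCC1(CC(=O)OC)OCCO1 | intermediate
17 | 2‑(2‑ethyl‑1,3‑dioxolan‑2‑yl)acetaldehyde | CCC1(CC=O)OCCO1 | intermediate
18 | (4S,5S)‑anti aldol adduct, C5‑OH | COc1ccc(COCCC(=O)[C@@H](COCc2ccc(OC)cc2)[C@@H](O)CC3(CC)OCCO3)cc1 | intermediate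
19 | (4S,5S)‑C1–C8 ketone, C5‑OTES | COc1ccc(COCCC(=O)[C@@H](COCc2ccc(OC)cc2)[C@@H](O[Si](CC)(CC)CC)CC3(CC)OCCO3)cc1 | intermediate
20 | protected C1–C15 aldol adduct (5S,6S,8R,9S,12S) | C/C=C\[C@H](C)/C=C(C)\[C@@H](O)[C@@H](COCc1ccc(OC)cc1)C(=O)[C@@H](COCc1ccc(OC)cc1)[C@@H](O[Si](CC)(CC)CC)CC1(CC)OCCO1 | intermediate
21 | triol after PMB removal (C5‑OTES, C3 ketal) | C/C=C\[C@H](C)/C=C(C)\[C@@H](O)[C@@H](CO)C(=O)[C@@H](CO)[C@@H](O[Si](CC)(CC)CC)CC1(CC)OCCO1 | intermediate
22 | 10,11‑deoxy alkene precursor (5S,6S,8R,9S,10Z,12S,13Z) | C/C=C\[C@H](C)/C=C(C)\[C@@H](O)[C@@H](CO)C(=O)[C@@H](CO)[C@@H](O)CC(=O)CC | intermediate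
23 | myriaporone 4 | C/C=C\[C@H](C)[C@@H]1O[C@]1(C)[C@@H](O)[C@@H](CO)C(=O)[C@@H](CO)[C@@H](O)CC(=O)CC | target

---

**Totals**
- Total step count: 20
- Longest linear sequence: 12 steps (Steps 1–8, then 17–20, from Roche ester 1); the branch from 10 is 10 steps.

**Three steps most likely to fail, with fallbacks**
1. Step 15 (reagent‑controlled anti aldol). The risks are moderate ee, an untested β‑alkoxy ketone substrate, and the sense of induction. Fallback: build 19 under auxiliary control. An Evans syn aldol of an N‑crotonyl oxazolidinone boron dienolate with 17 gives the α‑vinyl adduct. The acyl carbon becomes the C6 CH2OPMB arm (TES protection, LiBH4, PMB ether), and the vinyl group becomes C7 (ozonolysis, vinylMgBr, oxidation, oxa‑Michael addition of PMBOH).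
2. Step 17 (substrate‑controlled fragment aldol). The risks are insufficient facial control from C6 and isomerisation of the Z enal. Fallback: reverse the assembly so that C8/C9 are set under reagent control. Ketone 14 is first combined with dienal 9 using the chiral bromoborane, and the diastereomers are separated at that stage. After TES protection, the C5–C6 bond is made last with the inexpensive aldehyde 17.
3. Step 19 (acidic unmasking next to an allylic alcohol and two β‑hydroxy ketones). The risks are dehydration, allylic transposition, or incomplete ketal cleavage. Fallback: carry C3 as a 1,3‑dithiane instead, made from 15 with propane‑1,3‑dithiol and then DIBAL. Remove the TES group with HF·pyridine and unmask the dithiane oxidatively (PhI(OCOCF3)2 or MeI/CaCO3) before the epoxidation, so that no aqueous acid is needed.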